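**Plan**

1. Last cuts: the three benzyl ethers (O5, O7, pyrone O4). Before that, the C8 ketone is cut on both sides of its carbonyl carbon into an aryl iodide, CO and a 2-methylprop-1-enylstannane.
2. Central cut: pyrone C4–C5 and O1–C2. Pyrone C2–C3–C4 is a malonyl unit whose middle carbon C3 already bears the CH2 link to ring A, and O1–C6–C5 is the enol O–C=C of 3-pentanone. A symmetric bis-acid chloride and a symmetric ketone enol ether can combine in one way only (methyl on C5, ethyl on C6).
3. The malonyl handle goes back through a Meldrum's acid adduct to a C6 aldehyde on 7-O-benzylpinocembrin, ortho to the 5-OH. The C8 iodide is placed para to the same hydroxyl.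
4. Forward order: the chromanone (rings A and C) is bought intact; ring A is formylated at C6 and iodinated at C8, the malonyl chain is attached, the pyrone ring is closed, the C8 enone is made by carbonylation, and the benzyl groups are removed.
5. Stereochemistry: the single stereocentre C2 (S) comes from natural (S)-pinocembrin and is preserved because the flavanone never meets a base strong enough to open the pyranone ring.

Key step: step 9

Assumption: commercial natural pinocembrin is the (2S) enantiomer. The benzylation of the pyrone in step 10 is drawn at O4; the 2-benzyloxy-4-pyranone isomer, if formed, would give the same final product. The E/Z composition of silyl enol ether 12 does not matter.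

**Route**

Step 1
Reactants: 1 (S)-pinocembrin
Product: 2 (2S)-7-(benzyloxy)-5-hydroxy-2-phenylchroman-4-one
Conditions: BnOH, PPh3, DIAD, THF, 0 °C → rt
Reagents that add atoms: benzyl alcohol, OCc1ccccc1
Why: Mitsunobu etherification, in which O7–H (a vinylogous acid para to the C4 carbonyl) protonates the betaine and is alkylated while O5–H stays locked in its hydrogen bond to C4=O, and the neutral medium leaves C2 untouched.

Step 2
Reactants: 2 (2S)-7-(benzyloxy)-5-hydroxy-2-phenylchroman-4-one
Product: 3 (2S)-7-(benzyloxy)-5-hydroxy-4-oxo-2-phenylchromane-6-carbaldehyde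
Conditions: MgCl2, Et3N, (CH2O)n, MeCN, 75 °C; then 1 M HCl
Reagents that add atoms: paraformaldehyde (formaldehyde), C=O
Why: Casnati–Skattebøl ortho-formylation, in which the magnesium 5-phenoxide binds formaldehyde and delivers it to C6 (the only free ortho carbon), a second formaldehyde oxidises the salicyl alkoxide by hydride transfer, and the chelated phenoxide, being a vinylogous carboxylate, does not acidify the C3 protons, so the pyranone ring should stay closed.

Step 3
Reactants: 3 (2S)-7-(benzyloxy)-5-hydroxy-4-oxo-2-phenylchromane-6-carbaldehyde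
Product: 4 (2S)-7-(benzyloxy)-5-hydroxy-8-iodo-4-oxo-2-phenylchromane-6-carbaldehyde
Conditions: NIS, TFA (cat.), MeCN, 0 °C → rt, dark
Reagents that add atoms: N-iodosuccinimide, O=C1CCC(=O)N1I
Why: Electrophilic aromatic iodination at C8, the last free carbon of ring A, which is para to the free 5-hydroxyl and flanked by two ether oxygens, whereas the benzyl and 2-phenyl rings are unactivated.

Step 4
Reactants: 4 (2S)-7-(benzyloxy)-5-hydroxy-8-iodo-4-oxo-2-phenylchromane-6-carbaldehyde
Product: 5 (2S)-5,7-bis(benzyloxy)-8-iodo-4-oxo-2-phenylchromane-6-carbaldehyde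
Conditions: BnBr, Ag2O, CH2Cl2, rt, dark
Reagents that add atoms: benzyl bromide, BrCc1ccccc1
Why: Silver-oxide-mediated Williamson-type O-benzylation, in which the phenol between two carbonyl groups is acidic enough to form the silver phenoxide and silver ion pulls bromide from benzyl bromide, so no soluble base is present that could trigger retro-oxa-Michael opening of the chromanone, whose ring oxygen is para to the formyl group.

Step 5
Reactants: 5 (2S)-5,7-bis(benzyloxy)-8-iodo-4-oxo-2-phenylchromane-6-carbaldehyde; 6 Meldrum's acid (2,2-dimethyl-1,3-dioxane-4,6-dione)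
Product: 8 5-{[(2S)-5,7-bis(benzyloxy)-8-iodo-4-oxo-2-phenylchroman-6-yl]methyl}-2,2-dimethyl-1,3-dioxane-4,6-dione, via arylidene Meldrum's acid 7 (not isolated)
Conditions: Hantzsch ester, L-proline (20 mol %), CH2Cl2–EtOH, rt
Reagents that add atoms: none
Why: Three-component reductive alkylation, in which proline-catalysed Knoevenagel condensation gives the strongly electrophilic arylidene Meldrum's acid, which takes a hydride from the Hantzsch ester at the benzylic carbon, while the ketone, the aryl iodide and the benzyl ethers do not react.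

Step 6
Reactants: 8 5-{[(2S)-5,7-bis(benzyloxy)-8-iodo-4-oxo-2-phenylchroman-6-yl]methyl}-2,2-dimethyl-1,3-dioxane-4,6-dione
Product: 9 2-{[(2S)-5,7-bis(benzyloxy)-8-iodo-4-oxo-2-phenylchroman-6-yl]methyl}propanedioic acid
Conditions: 2 M HCl, THF, 55 °C
Reagents that add atoms: water, O
Why: Acid-catalysed hydrolysis of the cyclic acylal releases acetone and the malonic acid at a temperature where a monosubstituted malonic acid should not yet decarboxylate and where the flavanone and the benzyl ethers tolerate dilute acid.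

Step 7
Reactants: 9 2-{[(2S)-5,7-bis(benzyloxy)-8-iodo-4-oxo-2-phenylchroman-6-yl]methyl}propanedioic acid
Product: 10 2-{[(2S)-5,7-bis(benzyloxy)-8-iodo-4-oxo-2-phenylchroman-6-yl]methyl}propanedioyl dichloride
Conditions: (COCl)2, DMF (cat.), CH2Cl2, 0 °C → rt; evaporate, use crude
Reagents that add atoms: oxalyl chloride, O=C(Cl)C(=O)Cl
Why: Acid chloride formation through the chloroiminium (Vilsmeier-type) species from DMF, on a substrate whose ring A has no free carbon or hydroxyl left to be acylated, and without base, so the ketene is not formed prematurely.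

Step 8
Reactants: 11 3-pentanone
Product: 12 (Z)-3-(trimethylsilyloxy)pent-2-ene
Conditions: TMSOTf, Et3N, Et2O, 0 °C; distil
Reagents that add atoms: trimethylsilyl trifluoromethanesulfonate, C[Si](C)(C)OS(=O)(=O)C(F)(F)F
Why: Soft enolisation and O-silylation of a symmetric ketone, which can give only one regioisomer, and the double-bond geometry (expected mainly Z) is irrelevant because this C=C becomes C5=C6 of the pyrone.

Step 9
Reactants: 10 2-{[(2S)-5,7-bis(benzyloxy)-8-iodo-4-oxo-2-phenylchroman-6-yl]methyl}propanedioyl dichloride; 12 (Z)-3-(trimethylsilyloxy)pent-2-ene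
Product: 14 (2S)-5,7-bis(benzyloxy)-6-[(6-ethyl-4-hydroxy-5-methyl-2-oxo-2H-pyran-3-yl)methyl]-8-iodo-2-phenylchroman-4-one, via diketo acid chloride 13 (not isolated)
Conditions: 12 (1.3 equiv, slow addition), CH2Cl2 (0.02 M), −78 °C → rt; aqueous work-up
Reagents that add atoms: none
Why: The nucleophilic carbon of the silyl enol ether attacks one acid chloride of 10 (directly, or through the chlorocarbonyl ketene formed by loss of HCl) and loses Me3SiCl, which gives the 2-methyl-1,3-diketone 13 and the C4–C5 bond. The enol oxygen of the propionyl ketone in 13 then attacks the remaining acid chloride in a 6-exo-trig acyl substitution that forms O1–C2 and closes the pyrone ring, and tautomerisation at C3 gives the aromatic 4-hydroxy-2-pyrone. The closest known reaction is the annulation of malonyl dichlorides or chlorocarbonyl ketenes with ketone silyl enol ethers to 4-hydroxy-2-pyrones. No stereocentre is created, and C2 is not at risk because the medium is cold and free of base. Only chemoselectivity is required: since both partners are symmetric, methyl must end on C5 and ethyl on C6; the silyl enol ether is far more nucleophilic than the flavanone ketone or the aryl ethers, and slow addition at high dilution should favour ring closure of 13 over a second intermolecular acylation or ketene oligomerisation.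

Step 10
Reactants: 14 (2S)-5,7-bis(benzyloxy)-6-[(6-ethyl-4-hydroxy-5-methyl-2-oxo-2H-pyran-3-yl)methyl]-8-iodo-2-phenylchroman-4-one
Product: 15 (2S)-5,7-bis(benzyloxy)-6-{[4-(benzyloxy)-6-ethyl-5-methyl-2-oxo-2H-pyran-3-yl]methyl}-8-iodo-2-phenylchroman-4-one
Conditions: BnOH, PPh3, DIAD, THF, 0 °C → rt
Reagents that add atoms: benzyl alcohol, OCc1ccccc1
Why: Mitsunobu etherification of the acidic 4-hydroxy-2-pyrone (a vinylogous carboxylic acid), a standard neutral route to 4-alkoxy-2-pyrones, which removes the proton that could otherwise protodestannylate the alkenylstannane in step 12.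

Step 11
Reactants: 16 2-methylprop-1-enylmagnesium bromide
Product: 17 tributyl(2-methylprop-1-enyl)stannane
Conditions: Bu3SnCl, THF, 0 °C → rt
Reagents that add atoms: tributyltin chloride, CCCC[Sn](Cl)(CCCC)CCCC
Why: Substitution at tin by the alkenyl Grignard reagent, the standard preparation of alkenylstannanes.

Step 12
Reactants: 15 (2S)-5,7-bis(benzyloxy)-6-{[4-(benzyloxy)-6-ethyl-5-methyl-2-oxo-2H-pyran-3-yl]methyl}-8-iodo-2-phenylchroman-4-one; 17 tributyl(2-methylprop-1-enyl)stannane
Product: 18 (2S)-5,7-bis(benzyloxy)-6-{[4-(benzyloxy)-6-ethyl-5-methyl-2-oxo-2H-pyran-3-yl]methyl}-8-(3-methylbut-2-enoyl)-2-phenylchroman-4-one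
Conditions: CO (3 atm), Pd2(dba)3 (5 mol %), AsPh3 (20 mol %), NMP, 70 °C
Reagents that add atoms: carbon monoxide, [C-]#[O+]
Why: Carbonylative Stille coupling, in which oxidative addition of the aryl iodide to zerovalent palladium, CO insertion at the di-ortho-substituted aryl–palladium bond, alkenyl transfer from tin and reductive elimination give the aryl alkenyl ketone under neutral conditions that leave the flavanone and the pyrone untouched.

Step 13
Reactants: 18 (2S)-5,7-bis(benzyloxy)-6-{[4-(benzyloxy)-6-ethyl-5-methyl-2-oxo-2H-pyran-3-yl]methyl}-8-(3-methylbut-2-enoyl)-2-phenylchroman-4-one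
Product: 19 (2S)-6-[(6-ethyl-4-hydroxy-5-methyl-2-oxo-2H-pyran-3-yl)methyl]-5,7-dihydroxy-8-(3-methylbut-2-enoyl)-2-phenylchroman-4-one (target)
Conditions: BCl3 (1 M in CH2Cl2), pentamethylbenzene, CH2Cl2, −78 °C; MeOH quench at −78 °C
Reagents that add atoms: none
Why: Lewis-acid cleavage of the benzyl ethers, each assisted by boron chelation to a neighbouring carbonyl (C4=O for O5, the C8 ketone for O7, the pyrone carbonyl through vinylogy for O4), with pentamethylbenzene trapping the benzyl cations by Friedel–Crafts alkylation so that ring A and the enone are not benzylated, and at −78 °C neither oxa-Michael closure of O7–H onto the enone nor epimerisation at C2 should occur.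

**Compound list**

1 | (S)-pinocembrin, (2S)-5,7-dihydroxy-2-phenylchroman-4-one | O=C1C[C@@H](c2ccccc2)Oc2cc(O)cc(O)c12 | starting material
2 | (2S)-7-(benzyloxy)-5-hydroxy-2-phenylchroman-4-one | O=C1C[C@@H](c2ccccc2)Oc2cc(OCc3ccccc3)cc(O)c12 | intermediate
3 | (2S)-7-(benzyloxy)-5-hydroxy-4-oxo-2-phenylchromane-6-carbaldehyde | O=Cc1c(OCc2ccccc2)cc2c(c1O)C(=O)C[C@@H](c1ccccc1)O2 | intermediate
4 | (2S)-7-(benzyloxy)-5-hydroxy-8-iodo-4-oxo-2-phenylchromane-6-carbaldehyde | O=Cc1c(OCc2ccccc2)c(I)c2c(c1O)C(=O)C[C@@H](c1ccccc1)O2 | intermediate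
5 | (2S)-5,7-bis(benzyloxy)-8-iodo-4-oxo-2-phenylchromane-6-carbaldehyde | O=Cc1c(OCc2ccccc2)c(I)c2c(c1OCc1ccccc1)C(=O)C[C@@H](c1ccccc1)O2 | intermediate
6 | Meldrum's acid, 2,2-dimethyl-1,3-dioxane-4,6-dione | CC1(C)OC(=O)CC(=O)O1 | starting material
7 | 5-{[(2S)-5,7-bis(benzyloxy)-8-iodo-4-oxo-2-phenylchroman-6-yl]methylidene}-2,2-dimethyl-1,3-dioxane-4,6-dione | CC1(C)OC(=O)C(=Cc2c(OCc3ccccc3)c(I)c3c(c2OCc2ccccc2)C(=O)C[C@@H](c2ccccc2)O3)C(=O)O1 | intermediate
8 | 5-{[(2S)-5,7-bis(benzyloxy)-8-iodo-4-oxo-2-phenylchroman-6-yl]methyl}-2,2-dimethyl-1,3-dioxane-4,6-dione | CC1(C)OC(=O)C(Cc2c(OCc3ccccc3)c(I)c3c(c2OCc2ccccc2)C(=O)C[C@@H](c2ccccc2)O3)C(=O)O1 | intermediate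
9 | 2-{[(2S)-5,7-bis(benzyloxy)-8-iodo-4-oxo-2-phenylchroman-6-yl]methyl}propanedioic acid | OC(=O)C(Cc1c(OCc2ccccc2)c(I)c2c(c1OCc1ccccc1)C(=O)C[C@@H](c1ccccc1)O2)C(=O)O | intermediate
10 | 2-{[(2S)-5,7-bis(benzyloxy)-8-iodo-4-oxo-2-phenylchroman-6-yl]methyl}propanedioyl dichloride | O=C(Cl)C(Cc1c(OCc2ccccc2)c(I)c2c(c1OCc1ccccc1)C(=O)C[C@@H](c1ccccc1)O2)C(=O)Cl | intermediate
11 | 3-pentanone | CCC(=O)CC | starting material
12 | (Z)-3-(trimethylsilyloxy)pent-2-ene | C/C=C(/CC)O[Si](C)(C)C | intermediate
13 | 2-{[(2S)-5,7-bis(benzyloxy)-8-iodo-4-oxo-2-phenylchroman-6-yl]methyl}-4-methyl-3,5-dioxoheptanoyl chloride (transient centres at C2 and C4 of the chain undefined) | CCC(=O)C(C)C(=O)C(Cc1c(OCc2ccccc2)c(I)c2c(c1OCc1ccccc1)C(=O)C[C@@H](c1ccccc1)O2)C(=O)Cl | intermediate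
14 | (2S)-5,7-bis(benzyloxy)-6-[(6-ethyl-4-hydroxy-5-methyl-2-oxo-2H-pyran-3-yl)methyl]-8-iodo-2-phenylchroman-4-one | CCc1oc(=O)c(Cc2c(OCc3ccccc3)c(I)c3c(c2OCc2ccccc2)C(=O)C[C@@H](c2ccccc2)O3)c(O)c1C | intermediate
15 | (2S)-5,7-bis(benzyloxy)-6-{[4-(benzyloxy)-6-ethyl-5-methyl-2-oxo-2H-pyran-3-yl]methyl}-8-iodo-2-phenylchroman-4-one | CCc1oc(=O)c(Cc2c(OCc3ccccc3)c(I)c3c(c2OCc2ccccc2)C(=O)C[C@@H](c2ccccc2)O3)c(OCc2ccccc2)c1C | intermediate
16 | 2-methylprop-1-enylmagnesium bromide | CC(C)=C[Mg]Br | starting material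
17 | tributyl(2-methylprop-1-enyl)stannane | CC(C)=C[Sn](CCCC)(CCCC)CCCC | intermediate
18 | (2S)-5,7-bis(benzyloxy)-6-{[4-(benzyloxy)-6-ethyl-5-methyl-2-oxo-2H-pyran-3-yl]methyl}-8-(3-methylbut-2-enoyl)-2-phenylchroman-4-one | CCc1oc(=O)c(Cc2c(OCc3ccccc3)c(C(=O)C=C(C)C)c3c(c2OCc2ccccc2)C(=O)C[C@@H](c2ccccc2)O3)c(OCc2ccccc2)c1C | intermediate
19 | (2S)-6-[(6-ethyl-4-hydroxy-5-methyl-2-oxo-2H-pyran-3-yl)methyl]-5,7-dihydroxy-8-(3-methylbut-2-enoyl)-2-phenylchroman-4-one | CCc1oc(=O)c(Cc2c(O)c(C(=O)C=C(C)C)c3c(c2O)C(=O)C[C@@H](c2ccccc2)O3)c(O)c1C | target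

**Summary**

Total step count: 13. Longest linear sequence: 11 steps (1, 2, 3, 4, 5, 6, 7, 9, 10, 12, 13 from (S)-pinocembrin); steps 8 and 11 prepare the two coupling partners.

Steps most likely to fail:

Step 9. The bis-acid chloride may lose HCl to a ketene that oligomerises. A second enol ether may be acylated before the ring closes. An acid chloride may also be captured by a neighbouring benzyl ether oxygen with loss of benzyl chloride. The fallback sets out from aldehyde 5 and returns at pyrone 14. It builds the pyrone first on the unsubstituted malonyl unit and then joins it to ring A by reductive alkylation. Malonyl dichloride and silyl enol ether 12 (Et2O, −78 °C → rt) should give 6-ethyl-4-hydroxy-5-methyl-2H-pyran-2-one F1. Compound F1, aldehyde 5 and Hantzsch ester with catalytic L-proline in CH2Cl2–EtOH should then condense to the Knoevenagel adduct 3-{[(2S)-5,7-bis(benzyloxy)-8-iodo-4-oxo-2-phenylchroman-6-yl]methylidene}-6-ethyl-5-methyl-2H-pyran-2,4(3H)-dione F2, which is reduced in the flask to 14.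

Step 12. CO insertion or alkenyl transfer at the crowded aryl–palladium centre may be slow, leading to CO-free coupling or reductive loss of iodine. The stannane may also be consumed by protodestannylation. The fallback sets out from iodide 15 and returns at ketone 18. Nozaki–Hiyama–Kishi addition of the aryl iodide to 3-methylbut-2-enal (CrCl2, NiCl2 cat., DMF, rt) attacks the aldehyde and spares the flavanone ketone and the pyrone. It should give (2S)-5,7-bis(benzyloxy)-6-{[4-(benzyloxy)-6-ethyl-5-methyl-2-oxo-2H-pyran-3-yl]methyl}-8-(1-hydroxy-3-methylbut-2-enyl)-2-phenylchroman-4-one F3 as a mixture of carbinol epimers. MnO2 (CH2Cl2, rt) should oxidise this benzylic, allylic alcohol to 18.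

Step 2. Formaldehyde may over-react to hydroxymethyl or diarylmethane products. The chelated phenoxide may react sluggishly. Long heating with the amine may also erode C2. The fallback sets out from 2 and returns at 3. It is a Rieche formylation with dichloromethyl methyl ether and TiCl4 (CH2Cl2, −78 → 0 °C), in which the titanium phenoxide steers the electrophile to C6 under acidic conditions. The intermediate (2S)-7-(benzyloxy)-6-[chloro(methoxy)methyl]-5-hydroxy-2-phenylchroman-4-one F4 is hydrolysed to 3 on aqueous work-up.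

**Further compounds**

F1 | step 9 | 6-ethyl-4-hydroxy-5-methyl-2H-pyran-2-one | CCc1oc(=O)cc(O)c1C
F2 | step 9 | 3-{[(2S)-5,7-bis(benzyloxy)-8-iodo-4-oxo-2-phenylchroman-6-yl]methylidene}-6-ethyl-5-methyl-2H-pyran-2,4(3H)-dione | CCC1=C(C)C(=O)C(=Cc2c(OCc3ccccc3)c(I)c3c(c2OCc2ccccc2)C(=O)C[C@@H](c2ccccc2)O3)C(=O)O1
F3 | step 12 | (2S)-5,7-bis(benzyloxy)-6-{[4-(benzyloxy)-6-ethyl-5-methyl-2-oxo-2H-pyran-3-yl]methyl}-8-(1-hydroxy-3-methylbut-2-enyl)-2-phenylchroman-4-one | CCc1oc(=O)c(Cc2c(OCc3ccccc3)c(C(O)C=C(C)C)c3c(c2OCc2ccccc2)C(=O)C[C@@H](c2ccccc2)O3)c(OCc2ccccc2)c1C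
F4 | step 2 | (2S)-7-(benzyloxy)-6-[chloro(methoxy)methyl]-5-hydroxy-2-phenylchroman-4-one | COC(Cl)c1c(OCc2ccccc2)cc2c(c1O)C(=O)C[C@@H](c1ccccc1)O2
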